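**Plan**

- Numbering: lactone O1, C2(=O), C3=C4, C5(O-acyl), C6; side chain C7–C13 (methyls on C7, C9, C11); acyl chain C1′–C8′ (CH2OH on C6′).
- Cuts: epoxide oxygen (last step); C5–O ester; the pyranone ring back to a 2-furylcarbinol (O1/C2–C5 = furan); C10–C11; C6–C(furan), which leaves furan and meso-2,4-dimethylglutaric anhydride. Acid half: C2′=C3′, the C3′ oxygen, C5′–C6′.
- Enabling feature: C6–C10 with its syn methyls on C7/C9 is a meso-2,4-dimethylglutarate in disguise, and the 5,6-dihydropyran-2-one ring with its C5 oxygen is an oxidised furan.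
- Forward: desymmetrising furyl acylation → C10 reduced and coupled to the butenyl unit → C6 carbinol → furan ring-expanded, oxidised, C5=O reduced → acylation with the dienoic acid → desilylation → epoxidation.
- Stereochemistry: C7/C9 from the meso anhydride (the Rh catalyst chooses the carbonyl); C6 by Ru transfer hydrogenation; C5 by hydride delivery anti to the C6 chain; C6′ by Rh/(S)-BINAP conjugate addition; C11/C12 by the ent-Shi ketone; alkene geometries from (E)-2-bromobut-2-ene, SeO2 and HWE.

Key step: step 1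

Assumption: the (S)-configured t-Bu-PHOX ligand is taken to direct step 1 to the carbonyl flanked by the future C7; if the sense is found to be opposite, its antipode is used and nothing else changes.

**Route**

Step 1
Reactants: 1 meso-2,4-dimethylglutaric anhydride; 2 furan
Product: 5 (2R,4S)-5-(furan-2-yl)-2,4-dimethyl-5-oxopentanoic acid, via 2-furyllithium 3 (not isolated), via 2-furylzinc chloride 4 (not isolated)
Conditions: 2, n-BuLi, THF, 0 °C; ZnCl2, 0 °C→rt; then 1, [Rh(cod)Cl]2 (2.5 mol%), (S)-t-Bu-PHOX (6 mol%), THF, 50 °C; 1 M HCl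
Reagents that add atoms: none
Why: Proposed new method: Rh(I)–phosphinooxazoline inserts into one of the two enantiotopic C(acyl)–O bonds of the meso anhydride (oxidative addition, enantio-determining), the acyl–Rh(III) carboxylate is transmetalated by 4, and reductive elimination gives the 2-furyl ketone while the other carbonyl leaves as an unreactive zinc carboxylate, so only mono-acylation occurs. The closest known reaction type is the Rh/t-Bu-PHOX-catalysed alkylative desymmetrisation of this same anhydride with alkylzinc reagents, together with Pd- and Rh-catalysed arylation of meso-succinic anhydrides by arylzincs; a 2-heteroarylzinc on a glutaric anhydride is the untested combination, in which sp2–Zn should transmetalate at least as fast as sp3–Zn and the α-branched acyl–Rh should resist decarbonylation. No ring is closed. C7 and C9 are not created but selected: they already exist as the syn (R,S) pair of the meso compound, and the chiral ligand decides which carbonyl becomes the C6 ketone, which fixes the product as (2R,4S). The step needs enantiotopic-group selectivity and retention of the stereocentre next to the new ketone; the mirror plane through C8 of the anhydride secures the first, and the neutral organozinc conditions secure the second.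

Step 2
Reactants: 5 (2R,4S)-5-(furan-2-yl)-2,4-dimethyl-5-oxopentanoic acid
Product: 6 (2S,4R)-1-(furan-2-yl)-5-hydroxy-2,4-dimethylpentan-1-one
Conditions: BH3·SMe2 (1.1 equiv), THF, −10→0 °C; MeOH, then aq. NaHCO3
Reagents that add atoms: none
Why: Chemoselective borane reduction of a carboxylic acid: the acid is consumed through its acyloxyborane much faster than BH3 attacks the conjugated 2-furyl ketone at ≤0 °C, and the non-basic medium leaves the stereocentre next to the ketone untouched.

Step 3
Reactants: 6 (2S,4R)-1-(furan-2-yl)-5-hydroxy-2,4-dimethylpentan-1-one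
Product: 7 (2S,4R)-1-(furan-2-yl)-5-iodo-2,4-dimethylpentan-1-one
Conditions: I2, PPh3, imidazole, CH2Cl2, 0 °C
Reagents that add atoms: iodine, II
Why: Appel-type iodination (PPh3/I2/imidazole) converts the primary alcohol into the iodide by SN2 at CH2, so neither stereocentre is involved and the aryl ketone is inert.

Step 4
Reactants: 7 (2S,4R)-1-(furan-2-yl)-5-iodo-2,4-dimethylpentan-1-one; 8 (E)-2-bromobut-2-ene
Product: 10 (2S,4R,6E)-1-(furan-2-yl)-2,4,6-trimethyloct-6-en-1-one, via alkylzinc iodide 9 (not isolated)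
Conditions: Zn dust (activated with TMSCl/1,2-dibromoethane), LiCl, THF, 30 °C; then 8, PdCl2(dppf) (3 mol%), THF, 45 °C
Reagents that add atoms: none
Why: Negishi sp3–sp2 coupling: zinc inserts into the primary C–I bond (alkylzinc iodides tolerate ketones) and Pd/dppf couples it with the alkenyl bromide faster than β-hydride elimination and with retention of the (E) geometry of 8, which sets the C11=C12 geometry.

Step 5
Reactants: 10 (2S,4R,6E)-1-(furan-2-yl)-2,4,6-trimethyloct-6-en-1-one
Product: 11 (1R,2S,4R,6E)-1-(furan-2-yl)-2,4,6-trimethyloct-6-en-1-ol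
Conditions: RuCl[(R,R)-TsDPEN](p-cymene) (2 mol%), HCO2H/Et3N (5:2), 30 °C
Reagents that add atoms: none
Why: Noyori–Ikariya asymmetric transfer hydrogenation of a 2-acylfuran: the (R,R)-catalyst should give the (R)-carbinol (C6), its outer-sphere CH/π-controlled transition state overriding the weak intrinsic bias of the adjacent methyl-bearing centre, and the unactivated alkene is not reduced.

Step 6
Reactants: 11 (1R,2S,4R,6E)-1-(furan-2-yl)-2,4,6-trimethyloct-6-en-1-ol
Product: 13 (2R)-2-[(2S,4R,6E)-4,6-dimethyloct-6-en-2-yl]-6-hydroxy-2H-pyran-3(6H)-one as anomer mixture, via Z-enedione aldehyde 12 (not isolated)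
Conditions: VO(acac)2 (5 mol%), t-BuOOH (1.3 equiv), CH2Cl2, 0 °C→rt
Reagents that add atoms: tert-butyl hydroperoxide, CC(C)(C)OO
Why: Achmatowicz rearrangement: hydroxyl-directed vanadium-peroxide oxidation of the furan gives 12, whose aldehyde is captured by the C6 hydroxyl (six-membered hemiacetal formation) to close the pyranone ring with C6 untouched, and the remote trisubstituted alkene, having no neighbouring hydroxyl, should not be epoxidised by this reagent.

Step 7
Reactants: 13 (2R)-2-[(2S,4R,6E)-4,6-dimethyloct-6-en-2-yl]-6-hydroxy-2H-pyran-3(6H)-one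
Product: 14 (6R)-6-[(2S,4R,6E)-4,6-dimethyloct-6-en-2-yl]-2H-pyran-2,5(6H)-dione
Conditions: Jones reagent (CrO3, aq. H2SO4), acetone, 0 °C, 15 min; crude product used at once
Reagents that add atoms: none
Why: Jones oxidation of the lactol to the lactone, the usual follow-up to an Achmatowicz product; the ene-dione lactone is base-sensitive at C6 and is therefore made under acid and carried on without storage.

Step 8
Reactants: 14 (6R)-6-[(2S,4R,6E)-4,6-dimethyloct-6-en-2-yl]-2H-pyran-2,5(6H)-dione
Product: 15 (5R,6R)-6-[(2S,4R,6E)-4,6-dimethyloct-6-en-2-yl]-5-hydroxy-5,6-dihydro-2H-pyran-2-one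
Conditions: NaBH4, CeCl3·7H2O, MeOH/CH2Cl2, −78 °C
Reagents that add atoms: none
Why: Luche 1,2-reduction: cerium-activated borohydride attacks the C5 ketone rather than the enoate, from the face anti to the C6 side chain on the nearly planar ene-dione ring (side chain antiperiplanar to the incoming hydride), which should place the new hydroxyl cis to the side chain, i.e. (5R).

Step 9
Reactants: 16 furan-2(5H)-one; 17 (2-methylprop-1-en-1-yl)boronic acid
Product: 18 (S)-4-(2-methylprop-1-en-1-yl)dihydrofuran-2(3H)-one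
Conditions: [Rh(OH)((S)-BINAP)]2 (1.5 mol%), 17 (2.5 equiv), dioxane/H2O (10:1), 50 °C
Reagents that add atoms: none
Why: Rhodium-catalysed asymmetric conjugate addition of an alkenylboronic acid to a butenolide (Hayashi–Miyaura type); with (S)-BINAP the alkenyl group should add to the β-carbon from the same face as in the cyclopentenone and δ-lactone cases, which corresponds to (S) at C6′.

Step 10
Reactants: 18 (S)-4-(2-methylprop-1-en-1-yl)dihydrofuran-2(3H)-one
Product: 19 (S)-2-(2-methylprop-1-en-1-yl)butane-1,4-diol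
Conditions: LiAlH4, THF, 0 °C; Fieser work-up
Reagents that add atoms: none
Why: Lithium aluminium hydride reduction of the lactone to the 1,4-diol; the lactone CH2O becomes the hydroxymethyl arm and the carbonyl arm becomes the hydroxyethyl arm, the stereocentre not being involved.

Step 11
Reactants: 19 (S)-2-(2-methylprop-1-en-1-yl)butane-1,4-diol
Product: 20 (S)-1,4-bis(tert-butyldimethylsilyloxy)-2-(2-methylprop-1-en-1-yl)butane
Conditions: TBSCl (2.4 equiv), imidazole, DMF, rt
Reagents that add atoms: tert-butyldimethylsilyl chloride, CC(C)(C)[Si](C)(C)Cl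
Why: Standard silylation of both primary alcohols; TBS is chosen because it should survive steps 12–15 and is removed by fluoride before the epoxide exists.

Step 12
Reactants: 20 (S)-1,4-bis(tert-butyldimethylsilyloxy)-2-(2-methylprop-1-en-1-yl)butane
Product: 22 (2E,4S)-6-(tert-butyldimethylsilyloxy)-4-[(tert-butyldimethylsilyloxy)methyl]-2-methylhex-2-enal, via allylic alcohol 21 (not isolated)
Conditions: SeO2 (0.5 equiv), t-BuOOH (3 equiv), salicylic acid (10 mol%), CH2Cl2, rt; filtration; MnO2, CH2Cl2, rt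
Reagents that add atoms: tert-butyl hydroperoxide, CC(C)(C)OO (oxygen relayed by catalytic selenium dioxide, O=[Se]=O)
Why: Selenium dioxide allylic oxidation (ene reaction, then [2,3]-shift) occurs at the more substituted alkene terminus and at the methyl group trans to the chain, giving the (E)-allylic alcohol 21, and MnO2 completes the oxidation to the (E)-enal, which fixes the 4′E geometry.

Step 13
Reactants: 22 (2E,4S)-6-(tert-butyldimethylsilyloxy)-4-[(tert-butyldimethylsilyloxy)methyl]-2-methylhex-2-enal; 23 triethyl phosphonoacetate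
Product: 24 ethyl (2E,4E,6S)-8-(tert-butyldimethylsilyloxy)-6-[(tert-butyldimethylsilyloxy)methyl]-4-methylocta-2,4-dienoate
Conditions: LiCl, DBU, MeCN, rt
Reagents that add atoms: none
Why: Horner–Wadsworth–Emmons olefination under Masamune–Roush conditions should give the (2E)-enoate with high selectivity, and the mild base touches neither the γ-stereocentre nor the silyl ethers.

Step 14
Reactants: 24 ethyl (2E,4E,6S)-8-(tert-butyldimethylsilyloxy)-6-[(tert-butyldimethylsilyloxy)methyl]-4-methylocta-2,4-dienoate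
Product: 25 (2E,4E,6S)-8-(tert-butyldimethylsilyloxy)-6-[(tert-butyldimethylsilyloxy)methyl]-4-methylocta-2,4-dienoic acid
Conditions: LiOH·H2O, THF/MeOH/H2O (3:1:1), rt; 0.5 M HCl to pH 4 at 0 °C
Reagents that add atoms: lithium hydroxide, [Li+].[OH-]
Why: Saponification of the ethyl ester; primary TBS ethers and the diene geometry are stable to LiOH at room temperature and to brief cold acidification.

Step 15
Reactants: 15 (5R,6R)-6-[(2S,4R,6E)-4,6-dimethyloct-6-en-2-yl]-5-hydroxy-5,6-dihydro-2H-pyran-2-one; 25 (2E,4E,6S)-8-(tert-butyldimethylsilyloxy)-6-[(tert-butyldimethylsilyloxy)methyl]-4-methylocta-2,4-dienoic acid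
Product: 27 (2R,3R)-2-[(2S,4R,6E)-4,6-dimethyloct-6-en-2-yl]-6-oxo-3,6-dihydro-2H-pyran-3-yl (2E,4E,6S)-8-(tert-butyldimethylsilyloxy)-6-[(tert-butyldimethylsilyloxy)methyl]-4-methylocta-2,4-dienoate, via mixed anhydride 26 (not isolated)
Conditions: 25, 2,4,6-trichlorobenzoyl chloride, Et3N, toluene, rt; then 15, DMAP, toluene, 0 °C→rt
Reagents that add atoms: none
Why: Yamaguchi esterification: the acid is activated as mixed anhydride 26 and transferred by DMAP to the C5 hydroxyl with retention at C5, under conditions mild enough to avoid β-elimination to the 2-pyranone.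

Step 16
Reactants: 27 (bis-TBS ester)
Product: 28 (2R,3R)-2-[(2S,4R,6E)-4,6-dimethyloct-6-en-2-yl]-6-oxo-3,6-dihydro-2H-pyran-3-yl (2E,4E,6S)-8-hydroxy-6-(hydroxymethyl)-4-methylocta-2,4-dienoate
Conditions: HF·pyridine, pyridine, THF, 0 °C→rt
Reagents that add atoms: none
Why: Fluoride-mediated cleavage of both primary TBS ethers under buffered HF·pyridine, which should leave the ester, the unsaturated lactone and the alkenes intact.

Step 17
Reactants: 28 (diol ester)
Product: 29 (2R,3R)-2-[(2S,4R)-5-[(2S,3S)-2,3-dimethyloxiran-2-yl]-4-methylpentan-2-yl]-6-oxo-3,6-dihydro-2H-pyran-3-yl (2E,4E,6S)-8-hydroxy-6-(hydroxymethyl)-4-methylocta-2,4-dienoate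
Conditions: ent-Shi ketone (L-fructose-derived diacetonide ketone, 0.3 equiv), Oxone, K2CO3, Bu4NHSO4 (cat.), MeCN/dimethoxymethane–aq. borate/EDTA buffer (pH ≈ 9.5), 0 °C; stopped at full conversion
Reagents that add atoms: Oxone (potassium peroxymonosulfate), [K+].[O-]S(=O)(=O)OO
Why: Shi asymmetric epoxidation: the electrophilic dioxirane should react with the only isolated, electron-rich trisubstituted alkene in preference to the ester-conjugated double bonds, and the spiro transition state of the ent-ketone delivers oxygen to the face that gives the (S,S)-epoxide, the D-fructose-derived ketone being known to give (R,R)-epoxides from (E)-trisubstituted alkenes.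

**Compound list**

1 | meso-2,4-dimethylglutaric anhydride, (3R,5S)-3,5-dimethyloxane-2,6-dione | C[C@@H]1C[C@H](C)C(=O)OC1=O | starting material
2 | furan | c1ccoc1 | starting material
3 | 2-furyllithium | [Li]c1ccco1 | intermediate
4 | 2-furylzinc chloride | Cl[Zn]c1ccco1 | intermediate
5 | (2R,4S)-5-(furan-2-yl)-2,4-dimethyl-5-oxopentanoic acid | O=C(c1ccco1)[C@@H](C)C[C@@H](C)C(=O)O | intermediate
6 | (2S,4R)-1-(furan-2-yl)-5-hydroxy-2,4-dimethylpentan-1-one | O=C(c1ccco1)[C@@H](C)C[C@@H](C)CO | intermediate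
7 | (2S,4R)-1-(furan-2-yl)-5-iodo-2,4-dimethylpentan-1-one | O=C(c1ccco1)[C@@H](C)C[C@@H](C)CI | intermediate
8 | (E)-2-bromobut-2-ene | C/C=C(\C)Br | starting material
9 | [(2R,4S)-5-(furan-2-yl)-2,4-dimethyl-5-oxopentyl]zinc iodide | O=C(c1ccco1)[C@@H](C)C[C@@H](C)C[Zn]I | intermediate
10 | (2S,4R,6E)-1-(furan-2-yl)-2,4,6-trimethyloct-6-en-1-one | O=C(c1ccco1)[C@@H](C)C[C@@H](C)C/C(C)=C/C | intermediate
11 | (1R,2S,4R,6E)-1-(furan-2-yl)-2,4,6-trimethyloct-6-en-1-ol | O[C@@H](c1ccco1)[C@@H](C)C[C@@H](C)C/C(C)=C/C | intermediate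
12 | (2Z,5R,6S,8R,10E)-5-hydroxy-6,8,10-trimethyl-4-oxododeca-2,10-dienal | O=C/C=C\C(=O)[C@H](O)[C@@H](C)C[C@@H](C)C/C(C)=C/C | intermediate
13 | (2R)-2-[(2S,4R,6E)-4,6-dimethyloct-6-en-2-yl]-6-hydroxy-2H-pyran-3(6H)-one (anomer mixture) | O=C1C=CC(O)O[C@@H]1[C@@H](C)C[C@@H](C)C/C(C)=C/C | intermediate
14 | (6R)-6-[(2S,4R,6E)-4,6-dimethyloct-6-en-2-yl]-2H-pyran-2,5(6H)-dione | O=C1C=CC(=O)O[C@@H]1[C@@H](C)C[C@@H](C)C/C(C)=C/C | intermediate
15 | (5R,6R)-6-[(2S,4R,6E)-4,6-dimethyloct-6-en-2-yl]-5-hydroxy-5,6-dihydro-2H-pyran-2-one | O[C@@H]1C=CC(=O)O[C@@H]1[C@@H](C)C[C@@H](C)C/C(C)=C/C | intermediate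
16 | furan-2(5H)-one | O=C1OCC=C1 | starting material
17 | (2-methylprop-1-en-1-yl)boronic acid | CC(C)=CB(O)O | starting material
18 | (S)-4-(2-methylprop-1-en-1-yl)dihydrofuran-2(3H)-one | O=C1C[C@@H](C=C(C)C)CO1 | intermediate
19 | (S)-2-(2-methylprop-1-en-1-yl)butane-1,4-diol | CC(C)=C[C@@H](CO)CCO | intermediate
20 | (S)-1,4-bis(tert-butyldimethylsilyloxy)-2-(2-methylprop-1-en-1-yl)butane | CC(C)=C[C@@H](CO[Si](C)(C)C(C)(C)C)CCO[Si](C)(C)C(C)(C)C | intermediate
21 | (2E,4S)-6-(tert-butyldimethylsilyloxy)-4-[(tert-butyldimethylsilyloxy)methyl]-2-methylhex-2-en-1-ol | OC/C(C)=C/[C@@H](CO[Si](C)(C)C(C)(C)C)CCO[Si](C)(C)C(C)(C)C | intermediate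
22 | (2E,4S)-6-(tert-butyldimethylsilyloxy)-4-[(tert-butyldimethylsilyloxy)methyl]-2-methylhex-2-enal | O=C/C(C)=C/[C@@H](CO[Si](C)(C)C(C)(C)C)CCO[Si](C)(C)C(C)(C)C | intermediate
23 | triethyl phosphonoacetate | CCOC(=O)CP(=O)(OCC)OCC | starting material
24 | ethyl (2E,4E,6S)-8-(tert-butyldimethylsilyloxy)-6-[(tert-butyldimethylsilyloxy)methyl]-4-methylocta-2,4-dienoate | CCOC(=O)/C=C/C(C)=C/[C@@H](CO[Si](C)(C)C(C)(C)C)CCO[Si](C)(C)C(C)(C)C | intermediate
25 | (2E,4E,6S)-8-(tert-butyldimethylsilyloxy)-6-[(tert-butyldimethylsilyloxy)methyl]-4-methylocta-2,4-dienoic acid | OC(=O)/C=C/C(C)=C/[C@@H](CO[Si](C)(C)C(C)(C)C)CCO[Si](C)(C)C(C)(C)C | intermediate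
26 | mixed anhydride of 25 with 2,4,6-trichlorobenzoic acid | O=C(OC(=O)/C=C/C(C)=C/[C@@H](CO[Si](C)(C)C(C)(C)C)CCO[Si](C)(C)C(C)(C)C)c1c(Cl)cc(Cl)cc1Cl | intermediate
27 | (2R,3R)-2-[(2S,4R,6E)-4,6-dimethyloct-6-en-2-yl]-6-oxo-3,6-dihydro-2H-pyran-3-yl (2E,4E,6S)-8-(tert-butyldimethylsilyloxy)-6-[(tert-butyldimethylsilyloxy)methyl]-4-methylocta-2,4-dienoate | CC(/C=C/C(=O)O[C@@H]1C=CC(=O)O[C@@H]1[C@@H](C)C[C@@H](C)C/C(C)=C/C)=C\[C@@H](CO[Si](C)(C)C(C)(C)C)CCO[Si](C)(C)C(C)(C)C | intermediate
28 | (2R,3R)-2-[(2S,4R,6E)-4,6-dimethyloct-6-en-2-yl]-6-oxo-3,6-dihydro-2H-pyran-3-yl (2E,4E,6S)-8-hydroxy-6-(hydroxymethyl)-4-methylocta-2,4-dienoate | CC(/C=C/C(=O)O[C@@H]1C=CC(=O)O[C@@H]1[C@@H](C)C[C@@H](C)C/C(C)=C/C)=C\[C@@H](CO)CCO | intermediate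
29 | (2R,3R)-2-[(2S,4R)-5-[(2S,3S)-2,3-dimethyloxiran-2-yl]-4-methylpentan-2-yl]-6-oxo-3,6-dihydro-2H-pyran-3-yl (2E,4E,6S)-8-hydroxy-6-(hydroxymethyl)-4-methylocta-2,4-dienoate | CC(/C=C/C(=O)O[C@@H]1C=CC(=O)O[C@@H]1[C@@H](C)C[C@@H](C)C[C@]1(C)O[C@H]1C)=C\[C@@H](CO)CCO | target

**Step count and risks**

Total steps: 17. Longest linear sequence: 11 (steps 1–8 and 15–17).

Step 1 (Proposed new method). The catalyst may fail to tell the two carbonyls apart with an sp2 zinc reagent, an uncatalysed background acylation may erode the enantiomeric purity, or the acyl–rhodium species may decarbonylate. Fallback, from 1 back to 5, with known chemistry: alkaloid-mediated methanolysis of 1 (quinidine or quinine, whichever gives the required enantiomer; MeOH, toluene, −55 °C) should give the hemiester (2S,4R)-5-methoxy-2,4-dimethyl-5-oxopentanoic acid F1. Oxalyl chloride with catalytic DMF converts it into methyl (2R,4S)-5-chloro-2,4-dimethyl-5-oxopentanoate F2. Pd(PPh3)4-catalysed acylation of 4 then gives methyl (2R,4S)-5-(furan-2-yl)-2,4-dimethyl-5-oxopentanoate F3. Hydrolysis with LiOH at 0 °C (or Me3SnOH if the centre next to the ketone starts to epimerise) returns 5.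

Step 8. The direction of hydride delivery is the least certain stereochemical point: attack could instead be axial on a half-chair with the side chain pseudo-equatorial, giving the 5-epimer, or conjugate reduction of the ene-dione could compete. Fallback, from 14 back to 27: if the trans alcohol (5S,6R)-6-[(2S,4R,6E)-4,6-dimethyloct-6-en-2-yl]-5-hydroxy-5,6-dihydro-2H-pyran-2-one F4 is the main product, it is united with 25 by Mitsunobu esterification (PPh3, DIAD, toluene, 0 °C). This inverts C5 and gives 27 directly; in F4 the C6 hydrogen is syn to the leaving group, so anti-elimination to the 2-pyranone is disfavoured. Both epimers therefore lead to 27, and a mixture can be separated and each part processed by its own method.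

Step 17. Over-oxidation at the C4′=C5′ double bond of the dienoate, hydrolysis or acyl migration of the acyloxy lactone in the basic buffer, or incomplete facial control giving an epoxide epimer that is hard to separate. Fallback, from 15 back to 29: the epoxidation is moved ahead of the fragment union, where no dienoate is present. 15 is treated with the ent-Shi ketone (1 equiv, Oxone, NaHCO3, pH ≈ 8, 0 °C) to give (5R,6R)-6-[(2S,4R)-5-[(2S,3S)-2,3-dimethyloxiran-2-yl]-4-methylpentan-2-yl]-5-hydroxy-5,6-dihydro-2H-pyran-2-one F5. Yamaguchi esterification with 25 through 26 gives the bis-TBS ether of 29, F6, and pyridine-buffered HF·pyridine (or TAS-F) then releases 29.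

**Further compounds**

F1 | step 1 | (2S,4R)-5-methoxy-2,4-dimethyl-5-oxopentanoic acid | OC(=O)[C@@H](C)C[C@@H](C)C(=O)OC
F2 | step 1 | methyl (2R,4S)-5-chloro-2,4-dimethyl-5-oxopentanoate | ClC(=O)[C@@H](C)C[C@@H](C)C(=O)OC
F3 | step 1 | methyl (2R,4S)-5-(furan-2-yl)-2,4-dimethyl-5-oxopentanoate | O=C(c1ccco1)[C@@H](C)C[C@@H](C)C(=O)OC
F4 | step 8 | (5S,6R)-6-[(2S,4R,6E)-4,6-dimethyloct-6-en-2-yl]-5-hydroxy-5,6-dihydro-2H-pyran-2-one | O[C@H]1C=CC(=O)O[C@@H]1[C@@H](C)C[C@@H](C)C/C(C)=C/C
F5 | step 17 | (5R,6R)-6-[(2S,4R)-5-[(2S,3S)-2,3-dimethyloxiran-2-yl]-4-methylpentan-2-yl]-5-hydroxy-5,6-dihydro-2H-pyran-2-one | O[C@@H]1C=CC(=O)O[C@@H]1[C@@H](C)C[C@@H](C)C[C@]1(C)O[C@H]1C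
F6 | step 17 | (2R,3R)-2-[(2S,4R)-5-[(2S,3S)-2,3-dimethyloxiran-2-yl]-4-methylpentan-2-yl]-6-oxo-3,6-dihydro-2H-pyran-3-yl (2E,4E,6S)-8-(tert-butyldimethylsilyloxy)-6-[(tert-butyldimethylsilyloxy)methyl]-4-methylocta-2,4-dienoate | CC(/C=C/C(=O)O[C@@H]1C=CC(=O)O[C@@H]1[C@@H](C)C[C@@H](C)C[C@]1(C)O[C@H]1C)=C\[C@@H](CO[Si](C)(C)C(C)(C)C)CCO[Si](C)(C)C(C)(C)C
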